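Gravicycle is disconnected through ring A, at its C(OAr)–CH and C(OH)–CH bonds. The key step exploits the alternating substitution of ring A (OH, the ether oxygen to ring B and the C14 methylene on every second carbon). This pattern maps onto a vinylketene (four carbons, released from a 3-alkylcyclobutenone on C14) and an aryloxyalkyne (two carbons, already on the crowded ring B oxygen). One thermal operation thus forms ring A and the 22-membered ring without any aryl–oxygen coupling. The precursor is a ring B ethynyl ether with two benzyl ethers whose (R)-silyloxy C1–C14 chain ends in a cyclobut-2-enone. Both termini travel masked, as dichlorovinyl ether and dimethyl ketal.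

Key step: step 14

Remarks on the chemistry
- Assumption on numbering: C1 is the carbinol carbon and C2–C14 are the thirteen methylenes, with C14 on ring A. Ring A is the 1,3,5-trisubstituted ring and ring B the 3,4,5-trioxygenated ring. With O > aryl > CH2 > H, the [C@H] of the target is (R).
- The two reactive termini cannot be made side by side. An ethynyl ether is a far better ketenophile than an alkyl alkyne, so dichloroketene would attack it first. A cyclobutenone does not survive the butyllithium that unveils the ethynyl ether.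
- The four-membered ring is therefore built first, on the simple chain fragment, and stored as a dimethyl ketal. The ynol ether is stored as an (E)-1,2-dichlorovinyl ether. Base unveils the alkyne, and then a trace of acid frees the enone.
- Carbon count: the C12 dibromide plus the propargylic carbon of propyne gives the thirteen methylenes. The two alkyne carbons become C3 and C2 of the cyclobutenone.
- The transient [2+2] adduct of the key step is a 4-alkenylcyclobut-2-enone.

Step 1
Reactants: 1 3,4,5-trihydroxybenzaldehyde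
Product: 3 4-(allyloxy)-3,5-bis(benzyloxy)benzaldehyde, via 4-(allyloxy)-3,5-dihydroxybenzaldehyde 2 (not isolated)
Conditions: allyl bromide (1.0 equiv), KHCO3, DMF, N2, 40 °C; then BnBr (2.3 equiv), K2CO3, 50 °C
Reagents that add atoms: allyl bromide C=CCBr; benzyl bromide BrCc1ccccc1
Why: Two-stage Williamson etherification: the 4-OH, conjugated with the para formyl group, is the most acidic phenol, so KHCO3 ionises only this site and the allyl group is placed there before K2CO3 and BnBr cap the two flanking phenols.

Step 2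
Reactants: 3 4-(allyloxy)-3,5-bis(benzyloxy)benzaldehyde
Product: 4 3,5-bis(benzyloxy)-4-hydroxybenzaldehyde
Conditions: Pd(PPh3)4 (2 mol%), morpholine, THF, rt
Reagents that add atoms: none
Why: Tsuji–Trost deallylation: zerovalent palladium ionises only the allyl aryl ether to a π-allyl complex that morpholine captures, so the benzyl ethers and the aldehyde stay intact and any isomeric material is removed at this phenol stage.

Step 3
Reactants: 4 3,5-bis(benzyloxy)-4-hydroxybenzaldehyde; 5 trichloroethylene
Product: 6 3,5-bis(benzyloxy)-4-{[(E)-1,2-dichloroethenyl]oxy}benzaldehyde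
Conditions: K2CO3, DMF, N2, 65 °C
Reagents that add atoms: none
Why: Nucleophilic vinylation with trichloroethylene: K2CO3 eliminates HCl from 5 to give dichloroacetylene in situ and the phenoxide adds anti across it, the standard route to aryl (E)-1,2-dichlorovinyl ethers, which should accept a hindered phenol because the electrophile is small and linear.

Step 4
Reactants: 7 propyne; 8 1,12-dibromododecane
Product: 10 15-bromopentadec-1-yne, via 1,3-dilithiopropyne 9 (not isolated)
Conditions: n-BuLi (2 equiv), TMEDA, Et2O/hexane, −78 °C to rt; then 8 (3 equiv), THF, −78 °C to rt; H2O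
Reagents that add atoms: none
Why: Alkylation of the propyne dianion (three-carbon homologation of an alkyl halide): the propargylic carbanion is the more reactive site, the acetylide end does not displace bromide without a polar cosolvent, and excess 8 enforces monoalkylation, which fixes thirteen methylenes between bromine and the alkyne.

Step 5
Reactants: 10 15-bromopentadec-1-yne; 11 trichloroacetyl chloride
Product: 12 3-(13-bromotridecyl)-4,4-dichlorocyclobut-2-en-1-one
Conditions: Zn–Cu couple, Et2O/DME, rt, slow addition of 11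
Reagents that add atoms: none
Why: Ketene–alkyne [2+2] cycloaddition: dichloroketene, released from 11 by zinc, bonds through its carbonyl carbon to the terminal alkyne carbon and so gives the 3-alkyl-4,4-dichloro regioisomer, while DME binds ZnCl2 and the primary bromide is inert.

Step 6
Reactants: 12 3-(13-bromotridecyl)-4,4-dichlorocyclobut-2-en-1-one
Product: 13 3-(13-bromotridecyl)cyclobut-2-en-1-one
Conditions: Zn dust, AcOH, TMEDA, EtOH, 0 °C to rt
Reagents that add atoms: none
Why: Reductive dechlorination of an α,α-dichloroketone by zinc through zinc enolates; the AcOH/TMEDA buffer avoids double-bond migration and over-reduction, and since the amine is held as acetate salt and zinc chelate the primary bromide should survive the short exposure.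

Step 7
Reactants: 13 3-(13-bromotridecyl)cyclobut-2-en-1-one
Product: 14 1-(13-bromotridecyl)-3,3-dimethoxycyclobut-1-ene
Conditions: MeOSiMe3 (3 equiv), TMSOTf (5 mol%), CH2Cl2, −78 °C; pyridine quench
Reagents that add atoms: methoxytrimethylsilane CO[Si](C)(C)C
Why: Noyori ketalisation: the aprotic silyl triflate conditions turn enones into ketals at low temperature without conjugate addition or double-bond shift, rehybridisation of the strained carbonyl carbon to sp3 helps, and cyclobutenedione monoketals made in this way are known to withstand organolithium reagents.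

Step 8
Reactants: 14 1-(13-bromotridecyl)-3,3-dimethoxycyclobut-1-ene; 6 3,5-bis(benzyloxy)-4-{[(E)-1,2-dichloroethenyl]oxy}benzaldehyde
Product: 16 rac-1-(3,5-bis(benzyloxy)-4-{[(E)-1,2-dichloroethenyl]oxy}phenyl)-14-(3,3-dimethoxycyclobut-1-en-1-yl)tetradecan-1-ol, via [13-(3,3-dimethoxycyclobut-1-en-1-yl)tridecyl]magnesium bromide 15 (not isolated)
Conditions: Mg, cat. I2, THF, 35 °C; then 6, THF, −40 to 0 °C; pH 7 buffer
Reagents that add atoms: none
Why: Grignard addition to a non-enolisable aromatic aldehyde, which is much faster than any reaction of the reagent with the ketal or the dichlorovinyl ether; C1 is racemic at this stage and is corrected in steps 9 and 10.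

Step 9
Reactants: 16 racemic carbinol
Product: 17 1-(3,5-bis(benzyloxy)-4-{[(E)-1,2-dichloroethenyl]oxy}phenyl)-14-(3,3-dimethoxycyclobut-1-en-1-yl)tetradecan-1-one
Conditions: activated MnO2, CH2Cl2, rt
Reagents that add atoms: none
Why: Benzylic alcohol oxidation with MnO2, a neutral heterogeneous oxidant that leaves the acid-labile ketal, the strained alkene and the dichlorovinyl ether alone.

Step 10
Reactants: 17 aryl alkyl ketone
Product: 18 (1R)-1-(3,5-bis(benzyloxy)-4-{[(E)-1,2-dichloroethenyl]oxy}phenyl)-14-(3,3-dimethoxycyclobut-1-en-1-yl)tetradecan-1-ol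
Conditions: (S)-2-methyl-CBS-oxazaborolidine (15 mol%), BH3·SMe2, THF, −20 °C, slow addition of 17; MeOH
Reagents that add atoms: none
Why: Corey–Bakshi–Shibata reduction: the (S)-oxazaborolidine binds BH3 and the ketone with the aryl group as the large substituent turned away from the catalyst and delivers hydride to the face that gives the (R)-alcohol, as for other aryl n-alkyl ketones, and the catalysed reduction is far faster than hydroboration of the trisubstituted cyclobutene.

Step 11
Reactants: 18 (R)-alcohol
Product: 19 (R)-tert-butyldimethylsilyl ether of 18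
Conditions: TBSCl, imidazole, DMF, rt
Reagents that add atoms: tert-butyldimethylsilyl chloride CC(C)(C)[Si](C)(C)Cl
Why: Imidazole-promoted silylation of a secondary alcohol at oxygen, in a basic medium that is safe for the ketal and with retention at C1.

Step 12
Reactants: 19 (R)-silyl ether with dichlorovinyl ether and ketal
Product: 22 (R)-ethynyl ether dimethyl ketal, via chloroethynyl ether 20 (not isolated), via lithium aryloxyacetylide 21 (not isolated)
Conditions: n-BuLi (3 equiv), THF, −78 to −30 °C; H2O, −78 °C
Reagents that add atoms: none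
Why: Dichlorovinyl ether to alkynyl ether conversion: the first equivalent of n-BuLi metalates the vinyl C–H and LiCl is lost to give 20, the second effects chlorine–lithium exchange to 21 and water protonates the acetylide, a standard route to aryl ethynyl ethers that the silyl ether, benzyl ethers and ketal tolerate at low temperature.

Step 13
Reactants: 22 (R)-ethynyl ether dimethyl ketal
Product: 23 3-[(14R)-14-[3,5-bis(benzyloxy)-4-(ethynyloxy)phenyl]-14-{[tert-butyl(dimethyl)silyl]oxy}tetradecyl]cyclobut-2-en-1-one
Conditions: PPTS (10 mol%), acetone/H2O 10:1, 0 °C to rt, close monitoring; NaHCO3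
Reagents that add atoms: water O
Why: Acid-catalysed ketal hydrolysis: ionisation to an allyl-stabilised oxocarbenium ion makes this dimethyl ketal far more acid-labile than the weakly basic aryl ethynyl ether (whose oxygen lone pair is shared with ring B) or the secondary silyl ether, so a trace of weak acid should free only the cyclobutenone.

Step 14
Reactants: 23 ethynyl ether cyclobutenone
Product: 28 macrocyclic phenol (ring A closed; ring B dibenzyl ether; (R)-C1 silyl ether), via vinylketene 24 (not isolated), via macrocyclic 4-alkenylcyclobutenone 25 (not isolated), via macrocyclic dienylketene 26 (not isolated), via cyclohexa-2,4-dienone tautomer 27 (not isolated)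
Conditions: dry degassed toluene, 0.5 mM, sealed vessel, 110 °C then 135 °C
Reagents that add atoms: none
Why: Proposed new method: heating opens the cyclobutenone of 23 reversibly (four-electron electrocyclic opening) to vinylketene 24, whose carbonyl carbon is attacked by the unsubstituted, electron-rich alkyne carbon in a [2+2] cycloaddition to give the 4-alkenylcyclobutenone 25, which opens to dienylketene 26, closes by six-electron electrocyclisation to dienone 27 and tautomerises to phenol 28. The closest known reaction type is the intermolecular Danheiser benzannulation of cyclobutenones with alkoxy- or siloxyalkynes, which delivers resorcinol monoethers of the same 1,3,5 pattern; the aryloxyalkyne partner and the macrocyclising mode are new. The 22-membered ring closes in the [2+2] event, end to end along the C1–C14 tether, when the oxygen-bearing alkyne carbon bonds to the ketene alpha carbon, and ring A closes in the six-electron step that rejoins the ketene carbon to the terminal methylene. No lasting stereocentre is formed (the sp3 ring-fusion carbon of 25 is planarised again) and the remote, silyl-protected (R)-C1 is not touched. Regiochemistry needs the ketene carbonyl carbon to meet the CH terminus of the alkyne, which the donor oxygen dictates, and ring closure must beat oligomerisation, which sub-millimolar concentration secures because unused 24 simply recloses to 23 and stays too dilute to dimerise. An aryl ethynyl ether has no sp3 C–H beta to oxygen and therefore cannot fragment by a retro-ene path at the temperature required.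

Step 15
Reactants: 28 macrocyclic phenol
Product: 29 (R)-C1 silyl ether of gravicycle (three free phenols)
Conditions: H2 (1 atm), 10% Pd/C, EtOAc, rt
Reagents that add atoms: none
Why: Catalytic hydrogenolysis of aryl benzyl ethers is fast under neutral conditions, whereas the secondary benzylic C1–O bond is shielded by the bulky silyl group and lacks acid activation, so it and the diaryl ether should persist.

Step 16
Reactants: 29 (R)-C1 silyl ether of gravicycle
Product: 30 gravicycle
Conditions: TBAF, AcOH (1:1, excess), THF, 0 °C to rt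
Reagents that add atoms: none
Why: Fluoride-induced desilylation driven by the strong Si–F bond; acetic acid keeps the phenols protonated, and because the ring B hydroxyls are meta to C1 no quinone methide can form, so the (R) centre is retained.

Compound list
1 | 3,4,5-trihydroxybenzaldehyde | O=Cc1cc(O)c(O)c(O)c1 | starting material
2 | 4-(allyloxy)-3,5-dihydroxybenzaldehyde | O=Cc1cc(O)c(OCC=C)c(O)c1 | intermediate
3 | 4-(allyloxy)-3,5-bis(benzyloxy)benzaldehyde | O=Cc1cc(OCc2ccccc2)c(OCC=C)c(OCc2ccccc2)c1 | intermediate
4 | 3,5-bis(benzyloxy)-4-hydroxybenzaldehyde | O=Cc1cc(OCc2ccccc2)c(O)c(OCc2ccccc2)c1 | intermediate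
5 | trichloroethylene | ClC=C(Cl)Cl | starting material
6 | 3,5-bis(benzyloxy)-4-{[(E)-1,2-dichloroethenyl]oxy}benzaldehyde | Cl/C=C(/Cl)Oc1c(OCc2ccccc2)cc(C=O)cc1OCc1ccccc1 | intermediate
7 | propyne | CC#C | starting material
8 | 1,12-dibromododecane | BrCCCCCCCCCCCCBr | starting material
9 | 1,3-dilithiopropyne | [Li]CC#C[Li] | intermediate
10 | 15-bromopentadec-1-yne | C#CCCCCCCCCCCCCCBr | intermediate
11 | trichloroacetyl chloride | ClC(Cl)(Cl)C(Cl)=O | starting material
12 | 3-(13-bromotridecyl)-4,4-dichlorocyclobut-2-en-1-one | O=C1C=C(CCCCCCCCCCCCCBr)C1(Cl)Cl | intermediate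
13 | 3-(13-bromotridecyl)cyclobut-2-en-1-one | O=C1C=C(CCCCCCCCCCCCCBr)C1 | intermediate
14 | 1-(13-bromotridecyl)-3,3-dimethoxycyclobut-1-ene | COC1(OC)C=C(CCCCCCCCCCCCCBr)C1 | intermediate
15 | [13-(3,3-dimethoxycyclobut-1-en-1-yl)tridecyl]magnesium bromide | COC1(OC)C=C(CCCCCCCCCCCCC[Mg]Br)C1 | intermediate
16 | racemic C1 carbinol (dichlorovinyl ether, dimethyl ketal) | Cl/C=C(/Cl)Oc1c(OCc2ccccc2)cc(cc1OCc1ccccc1)C(O)CCCCCCCCCCCCCC1=CC(OC)(OC)C1 | intermediate
17 | C1 ketone (dichlorovinyl ether, dimethyl ketal) | Cl/C=C(/Cl)Oc1c(OCc2ccccc2)cc(cc1OCc1ccccc1)C(=O)CCCCCCCCCCCCCC1=CC(OC)(OC)C1 | intermediate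
18 | (R)-C1 carbinol (dichlorovinyl ether, dimethyl ketal) | Cl/C=C(/Cl)Oc1c(OCc2ccccc2)cc(cc1OCc1ccccc1)[C@H](O)CCCCCCCCCCCCCC1=CC(OC)(OC)C1 | intermediate
19 | (R)-C1 TBS ether (dichlorovinyl ether, dimethyl ketal) | Cl/C=C(/Cl)Oc1c(OCc2ccccc2)cc(cc1OCc1ccccc1)[C@H](O[Si](C)(C)C(C)(C)C)CCCCCCCCCCCCCC1=CC(OC)(OC)C1 | intermediate
20 | (R)-chloroethynyl ether (TBS ether, dimethyl ketal) | ClC#COc1c(OCc2ccccc2)cc(cc1OCc1ccccc1)[C@H](O[Si](C)(C)C(C)(C)C)CCCCCCCCCCCCCC1=CC(OC)(OC)C1 | intermediate
21 | (R)-lithium aryloxyacetylide (TBS ether, dimethyl ketal) | [Li]C#COc1c(OCc2ccccc2)cc(cc1OCc1ccccc1)[C@H](O[Si](C)(C)C(C)(C)C)CCCCCCCCCCCCCC1=CC(OC)(OC)C1 | intermediate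
22 | (R)-ethynyl ether (TBS ether, dimethyl ketal) | C#COc1c(OCc2ccccc2)cc(cc1OCc1ccccc1)[C@H](O[Si](C)(C)C(C)(C)C)CCCCCCCCCCCCCC1=CC(OC)(OC)C1 | intermediate
23 | 3-[(14R)-14-[3,5-bis(benzyloxy)-4-(ethynyloxy)phenyl]-14-{[tert-butyl(dimethyl)silyl]oxy}tetradecyl]cyclobut-2-en-1-one (key-step precursor) | C#COc1c(OCc2ccccc2)cc(cc1OCc1ccccc1)[C@H](O[Si](C)(C)C(C)(C)C)CCCCCCCCCCCCCC1=CC(=O)C1 | intermediate
24 | (R)-vinylketene from ring opening of 23 | C#COc1c(OCc2ccccc2)cc(cc1OCc1ccccc1)[C@H](O[Si](C)(C)C(C)(C)C)CCCCCCCCCCCCCC(=C)C=C=O | intermediate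
25 | macrocyclic 3-aryloxy-4-alkenylcyclobut-2-enone ([2+2] adduct, ring-fusion carbon unassigned) | O=C1C=C2Oc3c(OCc4ccccc4)cc(cc3OCc3ccccc3)[C@H](O[Si](C)(C)C(C)(C)C)CCCCCCCCCCCCCC(=C)C12 | intermediate
26 | macrocyclic dienylketene | C=C1C=C(C=C=O)Oc2c(OCc3ccccc3)cc(cc2OCc2ccccc2)[C@H](O[Si](C)(C)C(C)(C)C)CCCCCCCCCCCCC1 | intermediate
27 | cyclohexa-2,4-dienone tautomer of 28 | O=C1CC2=CC(=C1)Oc1c(OCc3ccccc3)cc(cc1OCc1ccccc1)[C@H](O[Si](C)(C)C(C)(C)C)CCCCCCCCCCCCC2 | intermediate
28 | macrocycle with free ring A phenol, ring B benzyl ethers and (R)-C1 TBS ether (key-step product) | Oc1cc2cc(c1)Oc1c(OCc3ccccc3)cc(cc1OCc1ccccc1)[C@H](O[Si](C)(C)C(C)(C)C)CCCCCCCCCCCCC2 | intermediate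
29 | (R)-C1 TBS ether of gravicycle | Oc1cc2cc(c1)Oc1c(O)cc(cc1O)[C@H](O[Si](C)(C)C(C)(C)C)CCCCCCCCCCCCC2 | intermediate
30 | gravicycle, (R) | Oc1cc2cc(c1)Oc1c(O)cc(cc1O)[C@H](O)CCCCCCCCCCCCC2 | target

Total step count: 16. Longest linear sequence: 13 steps (steps 4 to 16, from propyne and 1,12-dibromododecane). The ring B branch (steps 1 to 3) joins at step 8.

Steps most likely to fail

1. Step 14. Capture of the vinylketene by the alkyne of a second molecule (oligomerisation), or slow thermal decay of the ethynyl ether, may outrun the entropically costly ring closure.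
The fallback uses known chemistry, sets out from 4 and comes back at 29.
- Chan–Lam coupling of 4 with [3-(benzyloxy)-5-bromophenyl]boronic acid (Cu(OAc)2, pyridine, 4 Å sieves, air, CH2Cl2) should give the diaryl ether aldehyde F1.
- Negishi coupling with but-3-enylzinc bromide (PdCl2(dppf), THF) should give the butenyl arene F2.
- Undec-10-enylmagnesium bromide should give the racemic carbinol F3, and MnO2 the ketone F4.
- Asymmetric transfer hydrogenation (RuCl(p-cymene)[(R,R)-TsDPEN], HCO2H/Et3N) spares terminal alkenes and should give the (R)-alcohol F5.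
- TBSCl/imidazole should give the silyl ether F6.
- Ring-closing metathesis (second-generation Grubbs catalyst, CH2Cl2, high dilution) should give the 22-membered C11=C12 alkene F7 as an E/Z mixture.
- Hydrogenation over Pd/C in EtOAc then saturates the alkene and removes all three benzyl groups to give 29.

2. Step 13. Acid-catalysed hydration of the ethynyl ether, or loss of the silyl ether, may compete with ketal cleavage.
The fallback sets out from 19 and comes back at 23. The enone is stored at the alcohol oxidation level, so the last unveiling is a neutral oxidation.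
- Hydrolysis of the ketal before the alkyne exists (PPTS, wet acetone) should give the dichlorovinyl ether enone F8.
- Luche reduction (NaBH4, CeCl3·7H2O, MeOH) should give the cyclobutenol F9, an epimer mixture of no consequence.
- TESCl/imidazole should give the triethylsilyl ether F10.
- n-BuLi as in step 12 should give the ethynyl ether F11.
- HF·pyridine buffered with pyridine (THF, 0 °C) should remove only the triethylsilyl group and give the ethynyl ether cyclobutenol F12.
- Activated MnO2 (CH2Cl2, rt) should oxidise the allylic alcohol to 23.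

3. Step 7. Conjugate addition of the methoxy donor, double-bond migration or Lewis acid induced ring opening may take the place of clean ketalisation.
The fallback sets out from 13 and comes back at 23.
- Luche reduction of 13 should give the bromo cyclobutenol F13, and TESCl/imidazole its silyl ether F14.
- Magnesium insertion below 35 °C should give the Grignard reagent F15, and addition to 6 the racemic carbinol F16.
- MnO2 should give the ketone F17, and the reduction of step 10 the (R)-alcohol F18.
- TBSCl/imidazole should give the bis-silyl ether F10, from which the sequence given under step 13 (F11, then F12) leads to 23.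

Further compounds
F1 | step 14 | 3,5-bis(benzyloxy)-4-[3-(benzyloxy)-5-bromophenoxy]benzaldehyde | O=Cc1cc(OCc2ccccc2)c(Oc2cc(Br)cc(OCc3ccccc3)c2)c(OCc2ccccc2)c1
F2 | step 14 | 3,5-bis(benzyloxy)-4-[3-(benzyloxy)-5-(but-3-en-1-yl)phenoxy]benzaldehyde | O=Cc1cc(OCc2ccccc2)c(Oc2cc(CCC=C)cc(OCc3ccccc3)c2)c(OCc2ccccc2)c1
F3 | step 14 | rac-1-{3,5-bis(benzyloxy)-4-[3-(benzyloxy)-5-(but-3-en-1-yl)phenoxy]phenyl}dodec-11-en-1-ol | OC(CCCCCCCCCC=C)c1cc(OCc2ccccc2)c(Oc2cc(CCC=C)cc(OCc3ccccc3)c2)c(OCc2ccccc2)c1
F4 | step 14 | 1-{3,5-bis(benzyloxy)-4-[3-(benzyloxy)-5-(but-3-en-1-yl)phenoxy]phenyl}dodec-11-en-1-one | O=C(CCCCCCCCCC=C)c1cc(OCc2ccccc2)c(Oc2cc(CCC=C)cc(OCc3ccccc3)c2)c(OCc2ccccc2)c1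
F5 | step 14 | (1R)-1-{3,5-bis(benzyloxy)-4-[3-(benzyloxy)-5-(but-3-en-1-yl)phenoxy]phenyl}dodec-11-en-1-ol | C=CCCc1cc(OCc2ccccc2)cc(c1)Oc1c(OCc2ccccc2)cc(cc1OCc1ccccc1)[C@H](O)CCCCCCCCCC=C
F6 | step 14 | (R)-TBS ether of F5 | C=CCCc1cc(OCc2ccccc2)cc(c1)Oc1c(OCc2ccccc2)cc(cc1OCc1ccccc1)[C@H](O[Si](C)(C)C(C)(C)C)CCCCCCCCCC=C
F7 | step 14 | 22-membered C11=C12 alkene (E/Z), tri-O-benzyl, (R)-C1 TBS ether | c1ccccc1COc1cc2cc(c1)Oc1c(OCc3ccccc3)cc(cc1OCc1ccccc1)[C@H](O[Si](C)(C)C(C)(C)C)CCCCCCCCCC=CCC2
F8 | step 13 | (R)-TBS ether with dichlorovinyl ether and free cyclobut-2-enone | Cl/C=C(/Cl)Oc1c(OCc2ccccc2)cc(cc1OCc1ccccc1)[C@H](O[Si](C)(C)C(C)(C)C)CCCCCCCCCCCCCC1=CC(=O)C1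
F9 | step 13 | cyclobut-2-enol from F8 (ring carbinol epimers) | Cl/C=C(/Cl)Oc1c(OCc2ccccc2)cc(cc1OCc1ccccc1)[C@H](O[Si](C)(C)C(C)(C)C)CCCCCCCCCCCCCC1=CC(O)C1
F10 | step 13 | triethylsilyl ether of F9 | Cl/C=C(/Cl)Oc1c(OCc2ccccc2)cc(cc1OCc1ccccc1)[C@H](O[Si](C)(C)C(C)(C)C)CCCCCCCCCCCCCC1=CC(O[Si](CC)(CC)CC)C1
F11 | step 13 | ethynyl ether with TES-protected cyclobutenol | C#COc1c(OCc2ccccc2)cc(cc1OCc1ccccc1)[C@H](O[Si](C)(C)C(C)(C)C)CCCCCCCCCCCCCC1=CC(O[Si](CC)(CC)CC)C1
F12 | step 13 | ethynyl ether with free cyclobutenol | C#COc1c(OCc2ccccc2)cc(cc1OCc1ccccc1)[C@H](O[Si](C)(C)C(C)(C)C)CCCCCCCCCCCCCC1=CC(O)C1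
F13 | step 7 | 3-(13-bromotridecyl)cyclobut-2-en-1-ol | OC1C=C(CCCCCCCCCCCCCBr)C1
F14 | step 7 | {[3-(13-bromotridecyl)cyclobut-2-en-1-yl]oxy}triethylsilane | CC[Si](CC)(CC)OC1C=C(CCCCCCCCCCCCCBr)C1
F15 | step 7 | Grignard reagent from F14 | CC[Si](CC)(CC)OC1C=C(CCCCCCCCCCCCC[Mg]Br)C1
F16 | step 7 | racemic C1 carbinol (dichlorovinyl ether, TES-protected cyclobutenol) | Cl/C=C(/Cl)Oc1c(OCc2ccccc2)cc(cc1OCc1ccccc1)C(O)CCCCCCCCCCCCCC1=CC(O[Si](CC)(CC)CC)C1
F17 | step 7 | C1 ketone (dichlorovinyl ether, TES-protected cyclobutenol) | Cl/C=C(/Cl)Oc1c(OCc2ccccc2)cc(cc1OCc1ccccc1)C(=O)CCCCCCCCCCCCCC1=CC(O[Si](CC)(CC)CC)C1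
F18 | step 7 | (R)-C1 carbinol (dichlorovinyl ether, TES-protected cyclobutenol) | Cl/C=C(/Cl)Oc1c(OCc2ccccc2)cc(cc1OCc1ccccc1)[C@H](O)CCCCCCCCCCCCCC1=CC(O[Si](CC)(CC)CC)C1
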